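**Plan**

- Retrosynthesis: the two O-benzyl groups come off last. Ring B is opened at C2'–C3' (retro six-electron closure, then retro four-electron opening) to the 4-alkenylcyclobutenone 15. The C1'–C6' bond is cut (Stille) into vinylstannane 11 and chlorocyclobutenone 14 from dimethyl squarate. C3–C1' is cut (Sonogashira) to 3-iodochromone 7, and ring C is opened to acetophenone 5, made from phloroacetophenone.
- Forward order: ring A is bought and receives its C6 oxygen (Elbs) and methyl group. Ring C is closed by enaminone/iodine cyclisation. The C1'–C2' unit is attached and stannylated, the squarate four-membered ring is joined, and ring B is formed last by electrocyclic benzannulation before hydrogenolysis.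
- Enabling feature: ring B has a free C3'–OH next to C4'–OMe and C5'–OMe, with C2' and C6' unsubstituted. This maps onto a dienylketene from a 2,3-dimethoxycyclobutenone: C3' is the ketene carbon, C4' and C5' are the methoxy-bearing squarate carbons, C6' is the cyclobutenone CH, and C1'/C2' are the two carbons of the 1-(chromon-3-yl)vinyl group.
- Stereochemistry: irigenin is achiral. The only stereocentre on the route (C4 of 13, 14 and 15, racemic) disappears when ring B aromatises.

Key step: step 11

Remark: 13, 14 and 15 are racemates and are written without a stereodescriptor; the C4 centre is lost in step 11.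

**Route**

Step 1
Reactants: 1 1-(2,4,6-trihydroxyphenyl)ethan-1-one
Product: 2 1-[2,4-bis(benzyloxy)-6-hydroxyphenyl]ethan-1-one
Conditions: BnBr (2.1 equiv), K2CO3, DMF, rt
Reagents that add atoms: benzyl bromide, BrCc1ccccc1
Why: Williamson etherification, in which the C4 hydroxyl and one of the two equivalent ortho hydroxyls are alkylated while the remaining ortho hydroxyl, hydrogen-bonded to the acetyl carbonyl, should stay free.

Step 2
Reactants: 2 1-[2,4-bis(benzyloxy)-6-hydroxyphenyl]ethan-1-one
Product: 4 1-[2,4-bis(benzyloxy)-3,6-dihydroxyphenyl]ethan-1-one, via aryl sulfate 3 (not isolated)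
Conditions: K2S2O8 (1 equiv), aq. NaOH, pyridine, 0 °C to rt, argon; then aq. HCl, 80 °C
Reagents that add atoms: potassium peroxodisulfate, [K+].[K+].[O-]S(=O)(=O)OOS(=O)(=O)[O-]
Why: Elbs persulfate oxidation, in which the phenoxide attacks peroxodisulfate through its para carbon (C3, between the two benzyloxy groups) and acid hydrolysis of sulfate 3 should release the hydroquinone, the benzyl ethers and the ketone being inert to alkaline persulfate and to brief warming in dilute acid.

Step 3
Reactants: 4 1-[2,4-bis(benzyloxy)-3,6-dihydroxyphenyl]ethan-1-one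
Product: 5 1-[2,4-bis(benzyloxy)-6-hydroxy-3-methoxyphenyl]ethan-1-one
Conditions: MeI (1.05 equiv), K2CO3, acetone, 40 °C, argon
Reagents that add atoms: iodomethane, CI
Why: Williamson O-methylation, selective because the C6 hydroxyl is chelated to the carbonyl and much less nucleophilic than the free C3 hydroxyl, which becomes the C6 methoxy group of the chromone.

Step 4
Reactants: 5 1-[2,4-bis(benzyloxy)-6-hydroxy-3-methoxyphenyl]ethan-1-one
Product: 7 5,7-bis(benzyloxy)-3-iodo-6-methoxy-4H-chromen-4-one, via enaminone 6 (not isolated)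
Conditions: Me2NCH(OMe)2, 90 °C; evaporate; then I2, CHCl3, rt
Reagents that add atoms: N,N-dimethylformamide dimethyl acetal, COC(OC)N(C)C; iodine, II
Why: Enaminone condensation of the methyl ketone followed by iodine-induced cyclisation of the 2-hydroxyaryl enaminone (iodination at the α-carbon, attack of the only free phenol on the iminium carbon, loss of dimethylamine), so that ring C can close only to the 6-methoxy isomer because the other ortho oxygen is benzylated.

Step 5
Reactants: 7 5,7-bis(benzyloxy)-3-iodo-6-methoxy-4H-chromen-4-one; 8 ethynyltrimethylsilane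
Product: 9 5,7-bis(benzyloxy)-6-methoxy-3-[(trimethylsilyl)ethynyl]-4H-chromen-4-one
Conditions: PdCl2(PPh3)2 (cat.), CuI (cat.), Et3N, THF, rt
Reagents that add atoms: none
Why: Sonogashira coupling, favoured by fast oxidative addition of the α-iodoenone C–I bond, with a tertiary amine base that should not open the pyranone ring.

Step 6
Reactants: 9 5,7-bis(benzyloxy)-6-methoxy-3-[(trimethylsilyl)ethynyl]-4H-chromen-4-one
Product: 10 5,7-bis(benzyloxy)-3-ethynyl-6-methoxy-4H-chromen-4-one
Conditions: Bu4NF, AcOH, THF, 0 °C
Reagents that add atoms: none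
Why: Fluoride-induced cleavage of the alkynyl C–Si bond, buffered with acetic acid so that the electrophilic C2 of the chromone is not exposed to a basic medium.

Step 7
Reactants: 10 5,7-bis(benzyloxy)-3-ethynyl-6-methoxy-4H-chromen-4-one
Product: 11 5,7-bis(benzyloxy)-6-methoxy-3-[1-(tributylstannyl)vinyl]-4H-chromen-4-one
Conditions: Bu3SnH (slow addition), PdCl2(PPh3)2 (cat.), THF, 0 °C
Reagents that add atoms: tributyltin hydride, CCCC[SnH](CCCC)CCCC
Why: Palladium-catalysed syn-hydrostannation of a terminal alkyne, expected to place tin on the internal carbon as it does for ortho-substituted arylacetylenes and conjugated enynes, the flanking C4 carbonyl playing the role of the ortho substituent.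

Step 8
Reactants: 12 dimethyl squarate
Product: 13 4-hydroxy-2,3-dimethoxycyclobut-2-en-1-one (racemic)
Conditions: LiAlH(OtBu)3 (1 equiv), THF, −78 °C; pH 7 buffer, cold work-up
Reagents that add atoms: none
Why: 1,2-Reduction of one vinylogous ester carbonyl of a dialkyl squarate by a bulky hydride, which should stop at the mono-adduct at low temperature; the new C4 stereocentre is formed as a racemate and needs no control.

Step 9
Reactants: 13 4-hydroxy-2,3-dimethoxycyclobut-2-en-1-one (racemic)
Product: 14 4-chloro-2,3-dimethoxycyclobut-2-en-1-one (racemic)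
Conditions: SOCl2, pyridine, CH2Cl2, −20 to 0 °C; non-aqueous work-up, used at once
Reagents that add atoms: thionyl chloride, ClS(Cl)=O
Why: Chlorodehydroxylation of an activated secondary alcohol through its chlorosulfite, the established entry to 4-chlorocyclobutenones from 4-hydroxycyclobutenones; the product stays racemic.

Step 10
Reactants: 11 5,7-bis(benzyloxy)-6-methoxy-3-[1-(tributylstannyl)vinyl]-4H-chromen-4-one; 14 4-chloro-2,3-dimethoxycyclobut-2-en-1-one (racemic)
Product: 15 4-{1-[5,7-bis(benzyloxy)-6-methoxy-4-oxo-4H-chromen-3-yl]vinyl}-2,3-dimethoxycyclobut-2-en-1-one (racemic)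
Conditions: Pd2(dba)3 (cat.), P(2-furyl)3, CuI (cat.), dioxane, 25–40 °C
Reagents that add atoms: none
Why: Stille coupling in which zerovalent palladium inserts into the allylic-type C4–Cl bond, the alkenyl group is transferred from tin (helped by the weakly bound phosphine and CuI) and reductive elimination at C4 restores the conjugated vinylogous ester, a coupling known for 4-chlorocyclobutenones with alkenyl-, aryl- and heteroarylstannanes and run cool enough that ring opening of 15 stays slow.

Step 11
Reactants: 15 4-{1-[5,7-bis(benzyloxy)-6-methoxy-4-oxo-4H-chromen-3-yl]vinyl}-2,3-dimethoxycyclobut-2-en-1-one (racemic)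
Product: 18 5,7-di-O-benzylirigenin, via dienylketene 16 (not isolated), via cyclohexadienone 17 (not isolated)
Conditions: dioxane (0.02 M, degassed), 100 °C, argon
Reagents that add atoms: none
Why: Heating opens the cyclobutenone by conrotatory four-electron cleavage of the C1–C4 bond to dienylketene 16, and a disrotatory six-electron electrocyclisation then joins the ketene carbon (future C3') to the vinyl CH2 terminus (future C2') to give cyclohexadienone 17, which tautomerises to phenol 18. The closest known reaction type is the thermal benzannulation of 4-alkenyl- and 4-arylcyclobutenones to phenols. Ring B closes in a single mode, a thermally allowed six-electron electrocyclic closure of an all-carbon triene, made irreversible by aromatisation. No stereocentre is created, and the racemic C4 centre of 15 becomes the sp2 carbon C6'. The selectivity needed is that of the ketene geometry: inward or outward rotation of the C4 substituent gives two isomers of 16, but ring opening is reversible and only the isomer with the vinyl group cis to the ketene can cyclise, so the equilibrium drains through it, and the CH2=C unit is the only double bond placed to complete a hexatriene because the chromone C2=C3 bond lies one atom too far. The oxygen pattern is fixed by the substrate, since only the ketene carbonyl becomes a free hydroxyl while the two squarate methoxy groups remain ethers at C4' and C5', and the benzyl ethers on O5 and O7 leave no nucleophile to trap the ketene.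

Step 12
Reactants: 18 5,7-di-O-benzylirigenin
Product: 19 irigenin
Conditions: H2 (1 atm), 10% Pd/C, EtOAc–MeOH, rt, stopped after uptake of two equivalents
Reagents that add atoms: none
Why: Hydrogenolysis of aryl benzyl ethers, which should be much faster than reduction of the C2=C3 bond of the 3-arylchromone (a vinylogous ester), while the methyl ethers and the C3' phenol are untouched.

**Compound list**

1 | 1-(2,4,6-trihydroxyphenyl)ethan-1-one (phloroacetophenone) | CC(=O)c1c(O)cc(O)cc1O | starting material
2 | 1-[2,4-bis(benzyloxy)-6-hydroxyphenyl]ethan-1-one | CC(=O)c1c(O)cc(OCc2ccccc2)cc1OCc1ccccc1 | intermediate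
3 | potassium 3-acetyl-2,6-bis(benzyloxy)-4-hydroxyphenyl sulfate | CC(=O)c1c(O)cc(OCc2ccccc2)c(OS(=O)(=O)[O-])c1OCc1ccccc1.[K+] | intermediate
4 | 1-[2,4-bis(benzyloxy)-3,6-dihydroxyphenyl]ethan-1-one | CC(=O)c1c(O)cc(OCc2ccccc2)c(O)c1OCc1ccccc1 | intermediate
5 | 1-[2,4-bis(benzyloxy)-6-hydroxy-3-methoxyphenyl]ethan-1-one | CC(=O)c1c(O)cc(OCc2ccccc2)c(OC)c1OCc1ccccc1 | intermediate
6 | (E)-1-[2,4-bis(benzyloxy)-6-hydroxy-3-methoxyphenyl]-3-(dimethylamino)prop-2-en-1-one | CN(C)/C=C/C(=O)c1c(O)cc(OCc2ccccc2)c(OC)c1OCc1ccccc1 | intermediate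
7 | 5,7-bis(benzyloxy)-3-iodo-6-methoxy-4H-chromen-4-one | COc1c(OCc2ccccc2)cc2occ(I)c(=O)c2c1OCc1ccccc1 | intermediate
8 | ethynyltrimethylsilane | C#C[Si](C)(C)C | starting material
9 | 5,7-bis(benzyloxy)-6-methoxy-3-[(trimethylsilyl)ethynyl]-4H-chromen-4-one | COc1c(OCc2ccccc2)cc2occ(C#C[Si](C)(C)C)c(=O)c2c1OCc1ccccc1 | intermediate
10 | 5,7-bis(benzyloxy)-3-ethynyl-6-methoxy-4H-chromen-4-one | COc1c(OCc2ccccc2)cc2occ(C#C)c(=O)c2c1OCc1ccccc1 | intermediate
11 | 5,7-bis(benzyloxy)-6-methoxy-3-[1-(tributylstannyl)vinyl]-4H-chromen-4-one | COc1c(OCc2ccccc2)cc2occ(C(=C)[Sn](CCCC)(CCCC)CCCC)c(=O)c2c1OCc1ccccc1 | intermediate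
12 | dimethyl squarate (3,4-dimethoxycyclobut-3-ene-1,2-dione) | COC1=C(OC)C(=O)C1=O | starting material
13 | 4-hydroxy-2,3-dimethoxycyclobut-2-en-1-one (racemic) | COC1=C(OC)C(O)C1=O | intermediate
14 | 4-chloro-2,3-dimethoxycyclobut-2-en-1-one (racemic) | COC1=C(OC)C(Cl)C1=O | intermediate
15 | 4-{1-[5,7-bis(benzyloxy)-6-methoxy-4-oxo-4H-chromen-3-yl]vinyl}-2,3-dimethoxycyclobut-2-en-1-one (racemic) | COC1=C(OC)C(C(=C)c2coc3cc(OCc4ccccc4)c(OC)c(OCc4ccccc4)c3c2=O)C1=O | intermediate
16 | (3E)-5-[5,7-bis(benzyloxy)-6-methoxy-4-oxo-4H-chromen-3-yl]-2,3-dimethoxyhexa-1,3,5-trien-1-one (vinyl group cis to the ketene) | O=C=C(OC)/C(OC)=C\C(=C)c1coc2cc(OCc3ccccc3)c(OC)c(OCc3ccccc3)c2c1=O | intermediate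
17 | 5-[5,7-bis(benzyloxy)-6-methoxy-4-oxo-4H-chromen-3-yl]-2,3-dimethoxycyclohexa-2,4-dien-1-one | COC1=C(OC)C(=O)CC(c2coc3cc(OCc4ccccc4)c(OC)c(OCc4ccccc4)c3c2=O)=C1 | intermediate
18 | 5,7-di-O-benzylirigenin, 5,7-bis(benzyloxy)-3-(3-hydroxy-4,5-dimethoxyphenyl)-6-methoxy-4H-chromen-4-one | COc1cc(-c2coc3cc(OCc4ccccc4)c(OC)c(OCc4ccccc4)c3c2=O)cc(O)c1OC | intermediate
19 | irigenin, 5,7-dihydroxy-3-(3-hydroxy-4,5-dimethoxyphenyl)-6-methoxy-4H-chromen-4-one | COc1cc(-c2coc3cc(O)c(OC)c(O)c3c2=O)cc(O)c1OC | target

**Step count**

Total: 12 steps. Longest linear sequence: 10 steps (steps 1 to 7, then 10, 11 and 12); steps 8 and 9 form the two-step squarate branch.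

**Steps most likely to fail**

Step 10. The 1-substituted, electron-poor alkenyl group may transfer from tin to palladium too slowly. That would leave time for bond formation at the CH2 terminus (cine substitution), for decay of chloride 14, or for drift of the new double bond into conjugation with the four-membered ring. The fallback replaces tin by zinc, which transfers much faster. It sets out from 11: iododestannylation (I2, CH2Cl2, 0 °C) should give 5,7-bis(benzyloxy)-3-(1-iodovinyl)-6-methoxy-4H-chromen-4-one F1. Zinc insertion (Zn dust, LiCl, THF) should turn this into {1-[5,7-bis(benzyloxy)-6-methoxy-4-oxo-4H-chromen-3-yl]vinyl}zinc iodide F2, used in solution. Negishi coupling of F2 with 14 under Pd(PPh3)4 catalysis (an alkenylzinc halide with an allylic-type chloride) should come back to the route at 15.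

Step 9. The C4–Cl bond may ionise, since the cation is stabilised by the methoxy group at C2. Chloride could then remove an O-methyl group as chloromethane, or water could enter on work-up; either way the ring collapses to a cyclobutenedione. The fallback avoids a chloride leaving group and free chloride altogether. It sets out from 13: acylation (ClCO2Me, pyridine, CH2Cl2, −20 °C) should give methyl (2,3-dimethoxy-4-oxocyclobut-2-en-1-yl) carbonate (racemic) F3. This is coupled with stannane 11 under neutral conditions (Pd2(dba)3, P(2-furyl)3, THF, rt), as for allylic carbonates with organostannanes. Zerovalent palladium ionises the carbonate with loss of CO2, the methoxide formed takes up the tin, and the route is rejoined at 15.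

Step 7. Tin may be delivered to the terminal carbon instead of the internal one, and palladium/tin hydride may also reduce the C2=C3 bond of the chromone by conjugate addition. The fallback fixes the position of the metal by a carbonyl group instead of by hydrometalation. It sets out from 7: Stille coupling with tributyl(1-ethoxyvinyl)stannane (PdCl2(PPh3)2, toluene, 90 °C) should give 5,7-bis(benzyloxy)-3-(1-ethoxyvinyl)-6-methoxy-4H-chromen-4-one F4. Mild acid hydrolysis (aq. HCl, THF, rt) should give 3-acetyl-5,7-bis(benzyloxy)-6-methoxy-4H-chromen-4-one F5. Enol triflation of the methyl ketone (Tf2O, 2,6-di-tert-butyl-4-methylpyridine, CH2Cl2, 0 °C) should give 1-[5,7-bis(benzyloxy)-6-methoxy-4-oxo-4H-chromen-3-yl]vinyl trifluoromethanesulfonate F6. Palladium-catalysed stannylation (Bu3SnSnBu3, Pd(PPh3)4, LiCl, THF, 60 °C) should come back to the route at 11.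

**Further compounds**

F1 | step 10 | 5,7-bis(benzyloxy)-3-(1-iodovinyl)-6-methoxy-4H-chromen-4-one | COc1c(OCc2ccccc2)cc2occ(C(=C)I)c(=O)c2c1OCc1ccccc1
F2 | step 10 | {1-[5,7-bis(benzyloxy)-6-methoxy-4-oxo-4H-chromen-3-yl]vinyl}zinc iodide | COc1c(OCc2ccccc2)cc2occ(C(=C)[Zn]I)c(=O)c2c1OCc1ccccc1
F3 | step 9 | methyl (2,3-dimethoxy-4-oxocyclobut-2-en-1-yl) carbonate (racemic) | COC(=O)OC1C(OC)=C(OC)C1=O
F4 | step 7 | 5,7-bis(benzyloxy)-3-(1-ethoxyvinyl)-6-methoxy-4H-chromen-4-one | CCOC(=C)c1coc2cc(OCc3ccccc3)c(OC)c(OCc3ccccc3)c2c1=O
F5 | step 7 | 3-acetyl-5,7-bis(benzyloxy)-6-methoxy-4H-chromen-4-one | CC(=O)c1coc2cc(OCc3ccccc3)c(OC)c(OCc3ccccc3)c2c1=O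
F6 | step 7 | 1-[5,7-bis(benzyloxy)-6-methoxy-4-oxo-4H-chromen-3-yl]vinyl trifluoromethanesulfonate | C=C(OS(=O)(=O)C(F)(F)F)c1coc2cc(OCc3ccccc3)c(OC)c(OCc3ccccc3)c2c1=O
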